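The hydroxylated cyclohexene ring (ring A; carotenoid numbering: C1 gem-dimethyl carbon, C2 methylene, C3 carbinol carbon, C6 polyene-bearing sp2 carbon) is disconnected at C1–C2. The feature exploited is that quaternary C1 sits beside sp2 C6: written as a ketone, C6 makes C1 the α-carbon of an isopropyl ketone, while C2–C3–C4 map onto (R)-epichlorohydrin, which supplies the C3 configuration. The key step, a 6-(enolendo)-exo-tet enolate alkylation of an acyclic iodo ketone, closes ring A and creates quaternary C1 in one operation. The C6 ketone then becomes an enol triflate that receives C7; the C10 phosphonium salt is joined to commercial C30 β-apo-8′-carotenal and the alcohol is oleoylated.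

Key step: step 4

Remark (assumptions): compounds 1, 2, 11, 15 and 18 are taken as commercially available; compounds 4 to 8 are carried as mixtures of epimers at the methyl-bearing carbon that later becomes sp2 C5; all polyene work is done under argon in dim light.

Step 1
Reactants: 1 2-methylpentan-3-one; 2 (R)-epichlorohydrin [(2R)-2-(chloromethyl)oxirane]
Product: 4 (6R)-7-chloro-6-hydroxy-2,4-dimethylheptan-3-one, via lithium enolate 3 (not isolated)
Conditions: LiN(i-Pr)2, THF, −78 °C; then 2, BF3·OEt2, −78 °C; aq. NH4Cl
Reagents that add atoms: none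
Why: Kinetic deprotonation takes the less hindered CH2 of the ethyl group, and the lithium enolate should open the BF3-activated epoxide at its unsubstituted CH2 (Lewis-acid-promoted epoxide opening by an enolate), so the C–O stereocentre of 2 is not touched and becomes C3 (R), while the new methyl-bearing centre forms without control and is erased in step 5.

Step 2
Reactants: 4 (6R)-7-chloro-6-hydroxy-2,4-dimethylheptan-3-one
Product: 5 (6R)-6-[(tert-butyldimethylsilyl)oxy]-7-chloro-2,4-dimethylheptan-3-one
Conditions: TBSCl, imidazole, DMF, 0 → 25 °C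
Reagents that add atoms: tert-butyldimethylsilyl chloride (TBSCl), CC(C)(C)[Si](C)(C)Cl
Why: Standard silylation of a secondary alcohol, which also drains any cyclic hemiketal form and removes the alkoxide that would otherwise close onto the chloride as an epoxide in step 4.

Step 3
Reactants: 5 (6R)-6-[(tert-butyldimethylsilyl)oxy]-7-chloro-2,4-dimethylheptan-3-one
Product: 6 (6R)-6-[(tert-butyldimethylsilyl)oxy]-7-iodo-2,4-dimethylheptan-3-one
Conditions: NaI, butan-2-one, reflux
Reagents that add atoms: sodium iodide, [Na+].[I-]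
Why: Finkelstein halide exchange at the primary carbon, driven by precipitation of NaCl, gives the softer and better leaving group without touching the neighbouring stereocentre.

Step 4
Reactants: 6 (6R)-6-[(tert-butyldimethylsilyl)oxy]-7-iodo-2,4-dimethylheptan-3-one
Product: 8 (4R)-4-[(tert-butyldimethylsilyl)oxy]-2,2,6-trimethylcyclohexan-1-one, via potassium enolate 7 (not isolated)
Conditions: KOt-Bu, t-BuOH–THF, 0 → 25 °C, 0.02 M
Reagents that add atoms: none
Why: Reversible deprotonation by KOt-Bu gives the tetrasubstituted potassium enolate 7 on the isopropyl side, and its carbon (C1) displaces the primary iodide at C2 in an intramolecular SN2 reaction, which closes ring A and creates the quaternary gem-dimethyl carbon. The closest known reaction type is the endocyclic alkylation of an isopropyl ketone enolate by a tethered primary halide, which is known to give 2,2-dimethylcyclohexanones by C-alkylation. The six-membered ring closes in the 6-(enolendo)-exo-tet mode, which the ring-closure rules for enolates allow because the six-atom chain lets the halide-bearing carbon approach perpendicular to the enolate plane. No stereocentre is created at the new bond (C1 carries two methyl groups); the configuration at C3 comes unchanged from (R)-epichlorohydrin, and the methyl-bearing carbon is formed as an epimer mixture that step 5 converts into sp2 C5. The step needs C- over O-alkylation and reaction through the isopropyl-side enolate rather than the enolate on the other side. The soft iodide and the hydrogen-bonding t-BuOH favour attack through carbon, the second enolate could only close a four-membered ring and is returned to the productive one by proton exchange, and the silyl ether prevents epoxide formation.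

Step 5
Reactants: 8 (4R)-4-[(tert-butyldimethylsilyl)oxy]-2,2,6-trimethylcyclohexan-1-one
Product: 10 (4R)-4-[(tert-butyldimethylsilyl)oxy]-2,6,6-trimethylcyclohex-1-en-1-yl trifluoromethanesulfonate, via lithium enolate 9 (not isolated)
Conditions: LiN(i-Pr)2, THF, −78 → 0 °C; then PhNTf2, −78 → 25 °C
Reagents that add atoms: N-phenylbis(trifluoromethanesulfonimide) (PhNTf2), O=S(=O)(N(c1ccccc1)S(=O)(=O)C(F)(F)F)C(F)(F)F
Why: Only one α-hydrogen remains, so enolisation is regiospecific and O-sulfonylation (enol triflate formation) fixes the tetrasubstituted C5=C6 double bond, merges the epimers and activates C6 for carbon–carbon bond formation.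

Step 6
Reactants: 10 (4R)-4-[(tert-butyldimethylsilyl)oxy]-2,6,6-trimethylcyclohex-1-en-1-yl trifluoromethanesulfonate; 11 (tributylstannyl)methanol
Product: 12 [(4R)-4-[(tert-butyldimethylsilyl)oxy]-2,6,6-trimethylcyclohex-1-en-1-yl]methanol
Conditions: Pd(PPh3)4 (10 mol%), LiCl, 1,4-dioxane, 100 °C
Reagents that add atoms: none
Why: Stille cross-coupling, in which zerovalent palladium adds oxidatively into the vinyl triflate, chloride assists transfer of the hydroxymethyl group from tin and reductive elimination attaches C7 with the ring double bond kept in place.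

Step 7
Reactants: 12 [(4R)-4-[(tert-butyldimethylsilyl)oxy]-2,6,6-trimethylcyclohex-1-en-1-yl]methanol
Product: 14 {[(4R)-4-hydroxy-2,6,6-trimethylcyclohex-1-en-1-yl]methyl}triphenylphosphonium bromide, via silyl ether phosphonium salt 13 (not isolated)
Conditions: PPh3·HBr, MeOH, 25 → 40 °C
Reagents that add atoms: triphenylphosphine hydrobromide, [Br-].[PH+](c1ccccc1)(c1ccccc1)c1ccccc1
Why: Acid ionises the allylic alcohol to an allyl cation that triphenylphosphine captures at the primary terminus (the usual phosphonium salt formation of carotenoid chemistry), and the same acidic methanol should remove the silyl ether by methanolysis, while the homoallylic C3 carbinol does not ionise and keeps its configuration.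

Step 8
Reactants: 14 {[(4R)-4-hydroxy-2,6,6-trimethylcyclohex-1-en-1-yl]methyl}triphenylphosphonium bromide; 15 all-trans-β-apo-8′-carotenal
Product: 17 (3R)-β-cryptoxanthin [(3R)-β,β-caroten-3-ol], via phosphonium ylide 16 (not isolated)
Conditions: NaOMe, MeOH–CH2Cl2, 0 → 25 °C, dark, Ar; then n-heptane, reflux (Z → E)
Reagents that add atoms: none
Why: Wittig olefination of the C30 aldehyde with the semistabilised allylic ylide forms the C7=C8 bond, the hindered 7Z isomer formed alongside should isomerise thermally to the all-E polyene that crystallises, and the free hydroxyl is tolerated by the alkoxide base.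

Step 9
Reactants: 17 (3R)-β-cryptoxanthin; 18 oleoyl chloride [(9Z)-octadec-9-enoyl chloride]
Product: 19 (3R)-β,β-caroten-3-yl (9Z)-octadec-9-enoate (β-cryptoxanthin oleate, CNP0152321.1)
Conditions: pyridine, DMAP (cat.), CH2Cl2, 0 → 25 °C, dark, Ar
Reagents that add atoms: none
Why: Nucleophile-catalysed acylation of the secondary alcohol by the acid chloride (esterification) takes place at oxygen with retention at C3 and leaves the polyene and the cis double bond of the acyl chain untouched.

Compound list
1 | 2-methylpentan-3-one | CCC(=O)C(C)C | starting material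
2 | (R)-epichlorohydrin [(2R)-2-(chloromethyl)oxirane] | ClC[C@H]1CO1 | starting material
3 | lithium 4-methylpent-2-en-3-olate (kinetic enolate of 1, geometry not relevant) | CC=C([O-])C(C)C.[Li+] | intermediate
4 | (6R)-7-chloro-6-hydroxy-2,4-dimethylheptan-3-one (epimers at C4) | ClC[C@H](O)CC(C)C(=O)C(C)C | intermediate
5 | (6R)-6-[(tert-butyldimethylsilyl)oxy]-7-chloro-2,4-dimethylheptan-3-one | ClC[C@H](O[Si](C)(C)C(C)(C)C)CC(C)C(=O)C(C)C | intermediate
6 | (6R)-6-[(tert-butyldimethylsilyl)oxy]-7-iodo-2,4-dimethylheptan-3-one | IC[C@H](O[Si](C)(C)C(C)(C)C)CC(C)C(=O)C(C)C | intermediate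
7 | potassium (6R)-6-[(tert-butyldimethylsilyl)oxy]-7-iodo-2,4-dimethylhept-2-en-3-olate | IC[C@H](O[Si](C)(C)C(C)(C)C)CC(C)C([O-])=C(C)C.[K+] | intermediate
8 | (4R)-4-[(tert-butyldimethylsilyl)oxy]-2,2,6-trimethylcyclohexan-1-one (epimers at C6) | CC1(C)C[C@H](O[Si](C)(C)C(C)(C)C)CC(C)C1=O | intermediate
9 | lithium (4R)-4-[(tert-butyldimethylsilyl)oxy]-2,6,6-trimethylcyclohex-1-en-1-olate | CC1=C([O-])C(C)(C)C[C@H](O[Si](C)(C)C(C)(C)C)C1.[Li+] | intermediate
10 | (4R)-4-[(tert-butyldimethylsilyl)oxy]-2,6,6-trimethylcyclohex-1-en-1-yl trifluoromethanesulfonate | CC1=C(OS(=O)(=O)C(F)(F)F)C(C)(C)C[C@H](O[Si](C)(C)C(C)(C)C)C1 | intermediate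
11 | (tributylstannyl)methanol | CCCC[Sn](CCCC)(CCCC)CO | starting material
12 | [(4R)-4-[(tert-butyldimethylsilyl)oxy]-2,6,6-trimethylcyclohex-1-en-1-yl]methanol | CC1=C(CO)C(C)(C)C[C@H](O[Si](C)(C)C(C)(C)C)C1 | intermediate
13 | {[(4R)-4-[(tert-butyldimethylsilyl)oxy]-2,6,6-trimethylcyclohex-1-en-1-yl]methyl}triphenylphosphonium bromide | CC1=C(C[P+](c2ccccc2)(c2ccccc2)c2ccccc2)C(C)(C)C[C@H](O[Si](C)(C)C(C)(C)C)C1.[Br-] | intermediate
14 | {[(4R)-4-hydroxy-2,6,6-trimethylcyclohex-1-en-1-yl]methyl}triphenylphosphonium bromide | CC1=C(C[P+](c2ccccc2)(c2ccccc2)c2ccccc2)C(C)(C)C[C@H](O)C1.[Br-] | intermediate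
15 | all-trans-β-apo-8′-carotenal [(2E,4E,6E,8E,10E,12E,14E,16E)-2,6,11,15-tetramethyl-17-(2,6,6-trimethylcyclohex-1-en-1-yl)heptadeca-2,4,6,8,10,12,14,16-octaenal] | O=C/C(C)=C/C=C/C(C)=C/C=C/C=C(C)/C=C/C=C(C)/C=C/C1=C(C)CCCC1(C)C | starting material
16 | {[(4R)-4-hydroxy-2,6,6-trimethylcyclohex-1-en-1-yl]methylidene}triphenylphosphorane | CC1=C(C=P(c2ccccc2)(c2ccccc2)c2ccccc2)C(C)(C)C[C@H](O)C1 | intermediate
17 | (3R)-β-cryptoxanthin [(3R)-β,β-caroten-3-ol, all-E] | O[C@@H]1CC(C)=C(/C=C/C(C)=C/C=C/C(C)=C/C=C/C=C(C)/C=C/C=C(C)/C=C/C2=C(C)CCCC2(C)C)C(C)(C)C1 | intermediate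
18 | oleoyl chloride [(9Z)-octadec-9-enoyl chloride] | CCCCCCCC/C=C\CCCCCCCC(=O)Cl | starting material
19 | (3R)-β,β-caroten-3-yl (9Z)-octadec-9-enoate (β-cryptoxanthin oleate) | CCCCCCCC/C=C\CCCCCCCC(=O)O[C@@H]1CC(C)=C(/C=C/C(C)=C/C=C/C(C)=C/C=C/C=C(C)/C=C/C=C(C)/C=C/C2=C(C)CCCC2(C)C)C(C)(C)C1 | target

Total step count: 9. Longest linear sequence: 9 steps (steps 1 to 9 from 1 and 2; compounds 11, 15 and 18 are purchased).

Steps most likely to fail (the key step 4 is judged less exposed, because it rests on a close structural analogy):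

Step 1. The epoxide opening may be sluggish or unselective: the lithium ketone enolate may be consumed by proton transfer or self-aldol reaction under BF3, the amine may sequester the Lewis acid, or direct displacement of chloride may erode the enantiomeric purity. Fallback, from 1 back to 4: 1 is condensed with N,N-dimethylhydrazine (AcOH cat., EtOH, reflux) to 2-methylpentan-3-one N,N-dimethylhydrazone F1. The aza-enolate of F1 (LiN(i-Pr)2, THF, 0 °C, formed on the ethyl side) should open 2 at its CH2 without any Lewis acid (−78 → −20 °C) to give the chlorohydrin hydrazone F2. Buffered hydrolysis (CuCl2, aq. THF, pH 7) then releases 4.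

Step 6. Oxidative addition at the tetrasubstituted, doubly flanked triflate and transfer of the sp3 hydroxymethyl group from tin may both be slow, so that triflate hydrolysis, reduction or butyl transfer competes. Fallback, from 10 back to 12: methoxycarbonylation of 10 (Pd(OAc)2, 1,3-bis(diphenylphosphino)propane, CO 1 atm, MeOH, Et3N, DMF, 70 °C) replaces the transmetalation by insertion of the small CO molecule. It gives methyl (4R)-4-[(tert-butyldimethylsilyl)oxy]-2,6,6-trimethylcyclohex-1-ene-1-carboxylate F3, and i-Bu2AlH (CH2Cl2, −78 °C) reduces F3 to 12.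

Step 8. The hindered cyclogeranyl ylide may add slowly to the vinylogous aldehyde, and the hindered 7Z isomer may form in quantity, with loss of polyene during prolonged thermal isomerisation. Fallback, from 10 and 15 back to 17 (it replaces steps 6 to 8): 15 is converted by Takai–Hodgson olefination (Bu3SnCHBr2, CrCl2, LiI, THF–DMF, 25 °C) into the (E)-C31 vinylstannane F4. Stille coupling of F4 with 10 (Pd2(dba)3, AsPh3, N-methylpyrrolidone, 60 °C) forms the C6–C7 bond with the 7E geometry carried by the stannane and gives O-silyl β-cryptoxanthin F5. Bu4NF (THF, 0 °C) then frees 17.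

Further compounds
F1 | step 1 | 2-methylpentan-3-one N,N-dimethylhydrazone | CCC(=NN(C)C)C(C)C
F2 | step 1 | (6R)-7-chloro-6-hydroxy-2,4-dimethylheptan-3-one N,N-dimethylhydrazone | ClC[C@H](O)CC(C)C(=NN(C)C)C(C)C
F3 | step 6 | methyl (4R)-4-[(tert-butyldimethylsilyl)oxy]-2,6,6-trimethylcyclohex-1-ene-1-carboxylate | CC1=C(C(=O)OC)C(C)(C)C[C@H](O[Si](C)(C)C(C)(C)C)C1
F4 | step 8 | tributyl[(1E,3E,5E,7E,9E,11E,13E,15E,17E)-3,7,12,16-tetramethyl-18-(2,6,6-trimethylcyclohex-1-en-1-yl)octadeca-1,3,5,7,9,11,13,15,17-nonaen-1-yl]stannane | CCCC[Sn](CCCC)(CCCC)/C=C/C(C)=C/C=C/C(C)=C/C=C/C=C(C)/C=C/C=C(C)/C=C/C1=C(C)CCCC1(C)C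
F5 | step 8 | (3R)-3-[(tert-butyldimethylsilyl)oxy]-β,β-carotene (O-silyl β-cryptoxanthin) | CC(C)(C)[Si](C)(C)O[C@@H]1CC(C)=C(/C=C/C(C)=C/C=C/C(C)=C/C=C/C=C(C)/C=C/C=C(C)/C=C/C2=C(C)CCCC2(C)C)C(C)(C)C1
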